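## Retrosynthetic overview

1. Target 21 ⇐ macrodiolide 19 by one global unmasking (five aryl MOM ethers, two benzylic silyl ethers).
2. 12-Membered ring ⇐ intramolecular attack of the unit-A carboxylate on C2′ of the unit-B cis-epoxide (inversion at C2′, C1′–O released as a silyl ether). This is a new silyl-ester/epoxide chain reaction; the same reaction run intermolecularly joins acid 14 to epoxide 9.
3. Both (2R,3S)-oxiranes ⇐ Shi organocatalytic epoxidation of Z-propenyl arenes, first on achiral ester 8, then under catalyst control on 16.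
4. Both arenes ⇐ one Z-propenylbenzoic acid 7 (directed ortho-metalation of 5, then CO2): O-allylation gives unit A; a second, OMOM-directed metalation of its carboxylate with B(OMe)3/H2O2 adds the extra unit-B oxygen.
5. 5 ⇐ 2-methoxyresorcinol (MOM protection, C–H borylation, Suzuki coupling with (Z)-1-bromopropene). Ring order: unit-A oxirane, unit-B oxirane, 12-membered ring.

Assumption: the target is taken exactly as drawn (all four carbinol centres R). Unit A is the half whose ring keeps one aromatic H, unit B the fully substituted half; C1′ is the benzylic carbon and C2′ the methyl-bearing carbon.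

## Route

Step 1
Reactants: 1 2-methoxybenzene-1,3-diol
Product: 2 2-methoxy-1,3-bis(methoxymethoxy)benzene
Conditions: NaH, MOMCl, DMF, 0 °C → rt
Reagents that add atoms: chloromethyl methyl ether, COCCl
Why: Williamson O-alkylation of both phenoxides gives MOM ethers that later direct ortho-lithiation and add no aryl C–H bonds that would compete in the borylation.

Step 2
Reactants: 2 2-methoxy-1,3-bis(methoxymethoxy)benzene
Product: 3 2-[4-methoxy-3,5-bis(methoxymethoxy)phenyl]-4,4,5,5-tetramethyl-1,3,2-dioxaborolane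
Conditions: B2pin2, [Ir(OMe)(cod)]2 (1.5 mol%), 4,4′-di-tert-butyl-2,2′-bipyridine (3 mol%), THF, 80 °C
Reagents that add atoms: bis(pinacolato)diboron, CC1(C)OB(OC1(C)C)B1OC(C)(C)C(C)(C)O1
Why: sterically governed iridium-catalysed C–H borylation goes to C5, the only ring C–H without an ortho substituent.

Step 3
Reactants: 3 2-[4-methoxy-3,5-bis(methoxymethoxy)phenyl]-4,4,5,5-tetramethyl-1,3,2-dioxaborolane; 4 (Z)-1-bromoprop-1-ene
Product: 5 2-methoxy-1,3-bis(methoxymethoxy)-5-[(Z)-prop-1-en-1-yl]benzene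
Conditions: Pd(PPh3)4 (3 mol%), K3PO4, dioxane/H2O, 60 °C, sealed tube
Reagents that add atoms: none
Why: Suzuki–Miyaura coupling of an aryl boronate with an alkenyl bromide keeps the Z geometry of the bromide.

Step 4
Reactants: 5 2-methoxy-1,3-bis(methoxymethoxy)-5-[(Z)-prop-1-en-1-yl]benzene
Product: 7 3-methoxy-2,4-bis(methoxymethoxy)-6-[(Z)-prop-1-en-1-yl]benzoic acid, via aryllithium 6 (not isolated)
Conditions: n-BuLi, THF, −40 → −10 °C; dry CO2, −78 → 0 °C; cold 1 M HCl to pH 3, immediate extraction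
Reagents that add atoms: carbon dioxide, O=C=O
Why: directed ortho-metalation next to OMOM (the two ring C–H are equivalent and each flanks a MOM ether) is faster at low temperature than attack on the electron-rich β-methylstyrene unit, and carboxylation of the aryllithium gives the 2,6-disubstituted benzoic acid from which both units are made.

Step 5
Reactants: 7 3-methoxy-2,4-bis(methoxymethoxy)-6-[(Z)-prop-1-en-1-yl]benzoic acid
Product: 8 prop-2-en-1-yl 3-methoxy-2,4-bis(methoxymethoxy)-6-[(Z)-prop-1-en-1-yl]benzoate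
Conditions: allyl bromide, KHCO3, DMF, rt
Reagents that add atoms: allyl bromide, C=CCBr
Why: carboxylate O-alkylation (SN2 at allyl bromide) esterifies the hindered 2,6-disubstituted acid without any attack at its shielded carbonyl.

Step 6
Reactants: 8 prop-2-en-1-yl 3-methoxy-2,4-bis(methoxymethoxy)-6-[(Z)-prop-1-en-1-yl]benzoate
Product: 9 prop-2-en-1-yl 3-methoxy-2,4-bis(methoxymethoxy)-6-[(2R,3S)-3-methyloxiran-2-yl]benzoate
Conditions: Shi D-glucose-derived N-aryl spiro-oxazolidinone ketone (25 mol%), KHSO5 (as 2KHSO5·KHSO4·K2SO4), K2CO3, DME/CH2(OMe)2, aq. K2CO3–AcOH buffer (pH 8), Bu4NHSO4, −10 → 0 °C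
Reagents that add atoms: potassium peroxymonosulfate, [K+].[O-]S(=O)(=O)OO
Why: Shi asymmetric epoxidation with the ketone designed for cis-olefins epoxidises the electron-rich Z-styrene (the allyl ester alkene is inert) in the (1R,2S) sense established for cis-β-methylstyrenes, setting C1′ (R) and C2′ (S) of unit A from achiral material.

Step 7
Reactants: 7 3-methoxy-2,4-bis(methoxymethoxy)-6-[(Z)-prop-1-en-1-yl]benzoic acid
Product: 12 5-hydroxy-3-methoxy-2,4-bis(methoxymethoxy)-6-[(Z)-prop-1-en-1-yl]benzoic acid, via dilithiated benzoate 10 (not isolated), via dimethyl boronate 11 (not isolated)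
Conditions: s-BuLi (2.3 equiv), TMEDA, THF, −78 °C; B(OMe)3, −78 °C → rt; then 30% H2O2, AcOH, 0 °C
Reagents that add atoms: hydrogen peroxide, OO
Why: directed ortho-metalation of the unprotected benzoic acid, in which the first equivalent of s-BuLi makes the lithium carboxylate (both ortho positions blocked, shielded carbonyl inert to addition at −78 °C) and the second lithiates the only ring C–H, ortho to OMOM, after which borate trapping and peroxide oxidation of the aryl boronate install the extra unit-B oxygen.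

Step 8
Reactants: 12 5-hydroxy-3-methoxy-2,4-bis(methoxymethoxy)-6-[(Z)-prop-1-en-1-yl]benzoic acid
Product: 14 3-methoxy-2,4,5-tris(methoxymethoxy)-6-[(Z)-prop-1-en-1-yl]benzoic acid, via methoxymethyl ester 13 (not isolated)
Conditions: NaH (2.3 equiv), MOMCl (2.6 equiv), THF/DMF (4:1), 0 °C; then aq. KOH, MeOH, 50 °C, same flask; cold 1 M HCl to pH 3, immediate extraction
Reagents that add atoms: chloromethyl methyl ether, COCCl
Why: Williamson O-alkylation caps the hindered, oxidation-prone phenoxide at once and also alkylates the carboxylate, and the resulting methoxymethyl ester (an acyloxy acetal) is then saponified selectively because aryl MOM ethers are inert to hydroxide.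

Step 9
Reactants: 14 3-methoxy-2,4,5-tris(methoxymethoxy)-6-[(Z)-prop-1-en-1-yl]benzoic acid; 9 prop-2-en-1-yl 3-methoxy-2,4-bis(methoxymethoxy)-6-[(2R,3S)-3-methyloxiran-2-yl]benzoate
Product: 16 prop-2-en-1-yl 3-methoxy-2,4-bis(methoxymethoxy)-6-[(1R,2R)-2-({3-methoxy-2,4,5-tris(methoxymethoxy)-6-[(Z)-prop-1-en-1-yl]benzoyl}oxy)-1-(triethylsilyloxy)propyl]benzoate, via triethylsilyl ester 15 (not isolated)
Conditions: 14 (1.25 equiv), Et3SiCl, Et3N, toluene, 0 °C → rt, filter under argon; then 9, Bu4N[Ph3SiF2] (10 mol%), MeCN, 50 °C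
Reagents that add atoms: chlorotriethylsilane, CC[Si](Cl)(CC)CC
Why: Proposed new method: fluoride frees a catalytic amount of the tetrabutylammonium carboxylate of 14, which opens the cis-epoxide by SN2 at the methyl-bearing carbon (the benzylic carbon is shielded by the ortho ester and no Lewis acid lends it cationic character), inverting C2′ from S to R while C1′ stays R; the C1′ alkoxide is silylated at once by silyl ester 15, which regenerates the carboxylate and keeps the alkoxide from lactonising onto the neighbouring allyl ester; the closest known reaction types are the onium-carboxylate-catalysed addition of carboxylic acids to epoxides and the onium-salt-catalysed insertion of epoxides into active esters and silyl halides.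

Step 10
Reactants: 16 prop-2-en-1-yl 3-methoxy-2,4-bis(methoxymethoxy)-6-[(1R,2R)-2-({3-methoxy-2,4,5-tris(methoxymethoxy)-6-[(Z)-prop-1-en-1-yl]benzoyl}oxy)-1-(triethylsilyloxy)propyl]benzoate
Product: 17 prop-2-en-1-yl 3-methoxy-2,4-bis(methoxymethoxy)-6-[(1R,2R)-2-({3-methoxy-2,4,5-tris(methoxymethoxy)-6-[(2R,3S)-3-methyloxiran-2-yl]benzoyl}oxy)-1-(triethylsilyloxy)propyl]benzoate
Conditions: Shi D-glucose-derived N-aryl spiro-oxazolidinone ketone (30 mol%), KHSO5 (as 2KHSO5·KHSO4·K2SO4), K2CO3, DME/CH2(OMe)2, aq. K2CO3–AcOH buffer (pH 8), Bu4NHSO4, −10 → 0 °C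
Reagents that add atoms: potassium peroxymonosulfate, [K+].[O-]S(=O)(=O)OO
Why: a second Shi epoxidation under catalyst control (the existing stereocentres are remote) converts the unit-B Z-alkene into the (2R,3S)-oxirane, and the triethylsilyl ether and the esters are stable at pH 8.

Step 11
Reactants: 17 prop-2-en-1-yl 3-methoxy-2,4-bis(methoxymethoxy)-6-[(1R,2R)-2-({3-methoxy-2,4,5-tris(methoxymethoxy)-6-[(2R,3S)-3-methyloxiran-2-yl]benzoyl}oxy)-1-(triethylsilyloxy)propyl]benzoate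
Product: 19 penta-MOM macrodiolide bearing unit-A C1′–OSiEt3 and unit-B C1′–OSiMe3 (all four stereocentres R), via trimethylsilyl ester 18 (not isolated)
Conditions: Pd(PPh3)4 (5 mol%), 4-(trimethylsilyl)morpholine, CH2Cl2, rt; then syringe pump into Bu4N[Ph3SiF2] (20 mol%), N,O-bis(trimethylsilyl)acetamide (silyl shuttle), MeCN, 60 °C, final 2 mM
Reagents that add atoms: 4-(trimethylsilyl)morpholine, C[Si](C)(C)N1CCOCC1
Why: Proposed new method: the carboxylate/silyl-ester chain of step 9 run intramolecularly, the unit-A carboxylate attacking C2′ of the unit-B oxirane (its benzylic carbon is blocked by two ortho substituents) to close the 12-membered ring with inversion to R, while the silyl acetamide traps the C1′ alkoxide at high dilution before it can lactonise onto its ortho ester and then hands the silyl group back from another silyl ester to regenerate the carboxylate; the closest known reaction types are the zerovalent-palladium deallylation with N-silylamines that gives silyl esters directly and the carboxylate opening of epoxides to small-ring lactones.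

Step 12
Reactants: 19 penta-MOM macrodiolide bearing unit-A C1′–OSiEt3 and unit-B C1′–OSiMe3
Product: 21 target macrodiolide CNP0086623.2, via persilylated macrodiolide 20 (not isolated)
Conditions: Me3SiOTf, 2,2′-bipyridyl, MeCN, 0 °C → rt; then H2O; then HF·pyridine, pyridine, THF, 0 °C, same flask, argon
Reagents that add atoms: none
Why: the bipyridyl-buffered MOM-to-silyl exchange is a non-protic aryl MOM cleavage that keeps both benzylic oxygens silylated (no acid-promoted ionisation next to the ortho phenol of unit B), and buffered fluoride then frees all seven hydroxyls without touching the hindered diolide esters or the stereocentres.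

## Compound list

1 | 2-methoxybenzene-1,3-diol | COc1c(O)cccc1O | starting material
2 | 2-methoxy-1,3-bis(methoxymethoxy)benzene | COCOc1cccc(OCOC)c1OC | intermediate
3 | 2-[4-methoxy-3,5-bis(methoxymethoxy)phenyl]-4,4,5,5-tetramethyl-1,3,2-dioxaborolane | COCOc1cc(B2OC(C)(C)C(C)(C)O2)cc(OCOC)c1OC | intermediate
4 | (Z)-1-bromoprop-1-ene | C/C=C\Br | starting material
5 | 2-methoxy-1,3-bis(methoxymethoxy)-5-[(Z)-prop-1-en-1-yl]benzene | C/C=C\c1cc(OCOC)c(OC)c(OCOC)c1 | intermediate
6 | {3-methoxy-2,4-bis(methoxymethoxy)-6-[(Z)-prop-1-en-1-yl]phenyl}lithium | C/C=C\c1cc(OCOC)c(OC)c(OCOC)c1[Li] | intermediate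
7 | 3-methoxy-2,4-bis(methoxymethoxy)-6-[(Z)-prop-1-en-1-yl]benzoic acid | C/C=C\c1cc(OCOC)c(OC)c(OCOC)c1C(=O)O | intermediate
8 | prop-2-en-1-yl 3-methoxy-2,4-bis(methoxymethoxy)-6-[(Z)-prop-1-en-1-yl]benzoate | C/C=C\c1cc(OCOC)c(OC)c(OCOC)c1C(=O)OCC=C | intermediate
9 | prop-2-en-1-yl 3-methoxy-2,4-bis(methoxymethoxy)-6-[(2R,3S)-3-methyloxiran-2-yl]benzoate | C=CCOC(=O)c1c(OCOC)c(OC)c(OCOC)cc1[C@H]1O[C@H]1C | intermediate
10 | lithium 5-lithio-3-methoxy-2,4-bis(methoxymethoxy)-6-[(Z)-prop-1-en-1-yl]benzoate | C/C=C\c1c([Li])c(OCOC)c(OC)c(OCOC)c1C(=O)O[Li] | intermediate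
11 | lithium 5-(dimethoxyboranyl)-3-methoxy-2,4-bis(methoxymethoxy)-6-[(Z)-prop-1-en-1-yl]benzoate | C/C=C\c1c(B(OC)OC)c(OCOC)c(OC)c(OCOC)c1C(=O)O[Li] | intermediate
12 | 5-hydroxy-3-methoxy-2,4-bis(methoxymethoxy)-6-[(Z)-prop-1-en-1-yl]benzoic acid | C/C=C\c1c(O)c(OCOC)c(OC)c(OCOC)c1C(=O)O | intermediate
13 | methoxymethyl 3-methoxy-2,4,5-tris(methoxymethoxy)-6-[(Z)-prop-1-en-1-yl]benzoate | C/C=C\c1c(C(=O)OCOC)c(OCOC)c(OC)c(OCOC)c1OCOC | intermediate
14 | 3-methoxy-2,4,5-tris(methoxymethoxy)-6-[(Z)-prop-1-en-1-yl]benzoic acid | C/C=C\c1c(C(=O)O)c(OCOC)c(OC)c(OCOC)c1OCOC | intermediate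
15 | triethylsilyl 3-methoxy-2,4,5-tris(methoxymethoxy)-6-[(Z)-prop-1-en-1-yl]benzoate | C/C=C\c1c(C(=O)O[Si](CC)(CC)CC)c(OCOC)c(OC)c(OCOC)c1OCOC | intermediate
16 | prop-2-en-1-yl 3-methoxy-2,4-bis(methoxymethoxy)-6-[(1R,2R)-2-({3-methoxy-2,4,5-tris(methoxymethoxy)-6-[(Z)-prop-1-en-1-yl]benzoyl}oxy)-1-(triethylsilyloxy)propyl]benzoate | C=CCOC(=O)c1c(OCOC)c(OC)c(OCOC)cc1[C@@H](O[Si](CC)(CC)CC)[C@@H](C)OC(=O)c1c(OCOC)c(OC)c(OCOC)c(OCOC)c1/C=C\C | intermediate
17 | prop-2-en-1-yl 3-methoxy-2,4-bis(methoxymethoxy)-6-[(1R,2R)-2-({3-methoxy-2,4,5-tris(methoxymethoxy)-6-[(2R,3S)-3-methyloxiran-2-yl]benzoyl}oxy)-1-(triethylsilyloxy)propyl]benzoate | C=CCOC(=O)c1c(OCOC)c(OC)c(OCOC)cc1[C@@H](O[Si](CC)(CC)CC)[C@@H](C)OC(=O)c1c(OCOC)c(OC)c(OCOC)c(OCOC)c1[C@H]1O[C@H]1C | intermediate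
18 | trimethylsilyl ester corresponding to 17 (allyl replaced by SiMe3) | C[Si](C)(C)OC(=O)c1c(OCOC)c(OC)c(OCOC)cc1[C@@H](O[Si](CC)(CC)CC)[C@@H](C)OC(=O)c1c(OCOC)c(OC)c(OCOC)c(OCOC)c1[C@H]1O[C@H]1C | intermediate
19 | macrodiolide with the target skeleton, all five phenols as MOM ethers, unit-A C1′–OSiEt3, unit-B C1′–OSiMe3, all four stereocentres R | COc1c(OCOC)cc2c(c1OCOC)C(=O)O[C@H](C)[C@H](O[Si](C)(C)C)c1c(OCOC)c(OCOC)c(OC)c(OCOC)c1C(=O)O[C@H](C)[C@@H]2O[Si](CC)(CC)CC | intermediate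
20 | as 19 with the five MOM groups exchanged for SiMe3 | COc1c(O[Si](C)(C)C)cc2c(c1O[Si](C)(C)C)C(=O)O[C@H](C)[C@H](O[Si](C)(C)C)c1c(O[Si](C)(C)C)c(O[Si](C)(C)C)c(OC)c(O[Si](C)(C)C)c1C(=O)O[C@H](C)[C@@H]2O[Si](CC)(CC)CC | intermediate
21 | CNP0086623.2: 12-membered head-to-tail diolide of (1′R,2′R)-2-(1,2-dihydroxypropyl)-4,6-dihydroxy-5-methoxybenzoic acid (unit A) and (1′R,2′R)-2-(1,2-dihydroxypropyl)-3,4,6-trihydroxy-5-methoxybenzoic acid (unit B), each carboxyl esterified by the C2′–OH of the other unit | COc1c(O)cc2c(c1O)C(=O)O[C@H](C)[C@H](O)c1c(O)c(O)c(OC)c(O)c1C(=O)O[C@H](C)[C@@H]2O | target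

## Step count and risks

Total steps: 12. Longest linear sequence: 10 (steps 1, 2, 3, 4, 7, 8, 9, 10, 11, 12).

Steps most likely to fail:

Step 9 (new silyl-ester/epoxide coupling). Risks are attack at the benzylic carbon, or the C1′ alkoxide closing onto the allyl ester before it is silylated. The fallback uses known chemistry, sets out from 9 and 14 and returns at 16. Epoxide 9 is heated with CO2 and Bu4NBr; halide-catalysed carbonate formation goes by double inversion, so both centres are retained in the cis-carbonate prop-2-en-1-yl 3-methoxy-2,4-bis(methoxymethoxy)-6-[(4R,5S)-5-methyl-2-oxo-1,3-dioxolan-4-yl]benzoate F1. K2CO3 in MeOH removes the carbonate and the C1′ alkoxide closes onto the allyl ester to give the phthalide alcohol (3R)-3-[(1S)-1-hydroxyethyl]-6-methoxy-5,7-bis(methoxymethoxy)-2-benzofuran-1(3H)-one F2. Mitsunobu esterification of F2 with 14 (PPh3, DIAD, toluene) inverts the carbinol carbon to R and gives the phthalide ester (1R)-1-[(1R)-5-methoxy-4,6-bis(methoxymethoxy)-3-oxo-1,3-dihydro-2-benzofuran-1-yl]ethyl 3-methoxy-2,4,5-tris(methoxymethoxy)-6-[(Z)-prop-1-en-1-yl]benzoate F3. LiOH opens only the phthalide (the 2,6-disubstituted aroyl ester is inert), Et3SiOTf/2,6-lutidine silylates C1′–OH and the carboxylate, and aqueous K2CO3 work-up hydrolyses the silyl ester to 3-methoxy-2,4-bis(methoxymethoxy)-6-[(1R,2R)-2-({3-methoxy-2,4,5-tris(methoxymethoxy)-6-[(Z)-prop-1-en-1-yl]benzoyl}oxy)-1-(triethylsilyloxy)propyl]benzoic acid F4. Allyl bromide and KHCO3 in DMF then give 16.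

Step 11 (new macrocyclising version). Risks are oligomerisation, or loss of the alkoxide to phthalide formation with ring cleavage. The fallback is a Mitsunobu macrolactonisation, all known chemistry; it sets out from 9 and 14 and returns at 21. The side chain of a unit cannot be elaborated by known methods once its carboxyl is the inter-unit ester, so both units are elaborated first. Unit A: 9 is taken through the cyclic carbonate F1 to the phthalide alcohol F2 as above, silylated (Et3SiCl, imidazole) to (3R)-6-methoxy-5,7-bis(methoxymethoxy)-3-[(1S)-1-(triethylsilyloxy)ethyl]-2-benzofuran-1(3H)-one F5, opened with LiOH, silylated with t-BuMe2SiOTf/2,6-lutidine and freed from the silyl ester with K2CO3/MeOH to give 6-[(1R,2S)-1-(tert-butyldimethylsilyloxy)-2-(triethylsilyloxy)propyl]-3-methoxy-2,4-bis(methoxymethoxy)benzoic acid F6. Unit B: acid 14 is esterified with allyl bromide and KHCO3 in DMF to give prop-2-en-1-yl 3-methoxy-2,4,5-tris(methoxymethoxy)-6-[(Z)-prop-1-en-1-yl]benzoate F7. Shi epoxidation gives prop-2-en-1-yl 3-methoxy-2,4,5-tris(methoxymethoxy)-6-[(2R,3S)-3-methyloxiran-2-yl]benzoate F8, CO2/Bu4NBr gives prop-2-en-1-yl 3-methoxy-2,4,5-tris(methoxymethoxy)-6-[(4R,5S)-5-methyl-2-oxo-1,3-dioxolan-4-yl]benzoate F9, and K2CO3/MeOH gives (3R)-3-[(1S)-1-hydroxyethyl]-6-methoxy-4,5,7-tris(methoxymethoxy)-2-benzofuran-1(3H)-one F10. Mitsunobu coupling of F6 with F10 (inversion at the unit-B C2′) gives (1R)-1-[(1R)-5-methoxy-4,6,7-tris(methoxymethoxy)-3-oxo-1,3-dihydro-2-benzofuran-1-yl]ethyl 6-[(1R,2S)-1-(tert-butyldimethylsilyloxy)-2-(triethylsilyloxy)propyl]-3-methoxy-2,4-bis(methoxymethoxy)benzoate F11. LiOH opens the unit-B phthalide, t-BuMe2SiOTf protects its C1′–OH, and PPTS/MeOH removes the triethylsilyl ether and the silyl ester to give the seco acid 6-[(1R,2R)-1-(tert-butyldimethylsilyloxy)-2-({6-[(1R,2S)-1-(tert-butyldimethylsilyloxy)-2-hydroxypropyl]-3-methoxy-2,4-bis(methoxymethoxy)benzoyl}oxy)propyl]-3-methoxy-2,4,5-tris(methoxymethoxy)benzoic acid F12. Mitsunobu macrolactonisation (PPh3, DIAD, toluene, 2 mM) inverts the unit-A C2′ and closes the ring as the penta-MOM macrodiolide with both C1′ oxygens as tert-butyldimethylsilyl ethers F13, which the conditions of step 12 convert into 21.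

Step 10 (Shi epoxidation of the twisted, hexasubstituted Z-styrene in 16). Risks are low conversion or weak facial control. The fallback sets out from 16 and returns at 17. It replaces the dioxirane by metal–oxo transfer: Jacobsen–Katsuki epoxidation with (R,R)-N,N′-bis(3,5-di-tert-butylsalicylidene)-1,2-cyclohexanediaminomanganese chloride, NaOCl and 4-phenylpyridine N-oxide in CH2Cl2 at 0 °C. Cis-disubstituted aryl alkenes are the best substrates of this catalyst class, and the (R,R) complex gives the (1R,2S) sense; the diastereomers are separable at this stage. It makes no compound outside the list (none F0).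

Further compounds

F1 | step 9 | prop-2-en-1-yl 3-methoxy-2,4-bis(methoxymethoxy)-6-[(4R,5S)-5-methyl-2-oxo-1,3-dioxolan-4-yl]benzoate | C=CCOC(=O)c1c(OCOC)c(OC)c(OCOC)cc1[C@H]1OC(=O)O[C@H]1C
F2 | step 9 | (3R)-3-[(1S)-1-hydroxyethyl]-6-methoxy-5,7-bis(methoxymethoxy)-2-benzofuran-1(3H)-one | O=C1O[C@@H]([C@H](C)O)c2cc(OCOC)c(OC)c(OCOC)c12
F3 | step 9 | (1R)-1-[(1R)-5-methoxy-4,6-bis(methoxymethoxy)-3-oxo-1,3-dihydro-2-benzofuran-1-yl]ethyl 3-methoxy-2,4,5-tris(methoxymethoxy)-6-[(Z)-prop-1-en-1-yl]benzoate | O=C1O[C@@H]([C@@H](C)OC(=O)c3c(OCOC)c(OC)c(OCOC)c(OCOC)c3/C=C\C)c2cc(OCOC)c(OC)c(OCOC)c12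
F4 | step 9 | 3-methoxy-2,4-bis(methoxymethoxy)-6-[(1R,2R)-2-({3-methoxy-2,4,5-tris(methoxymethoxy)-6-[(Z)-prop-1-en-1-yl]benzoyl}oxy)-1-(triethylsilyloxy)propyl]benzoic acid | OC(=O)c1c(OCOC)c(OC)c(OCOC)cc1[C@@H](O[Si](CC)(CC)CC)[C@@H](C)OC(=O)c1c(OCOC)c(OC)c(OCOC)c(OCOC)c1/C=C\C
F5 | step 11 | (3R)-6-methoxy-5,7-bis(methoxymethoxy)-3-[(1S)-1-(triethylsilyloxy)ethyl]-2-benzofuran-1(3H)-one | O=C1O[C@@H]([C@H](C)O[Si](CC)(CC)CC)c2cc(OCOC)c(OC)c(OCOC)c12
F6 | step 11 | 6-[(1R,2S)-1-(tert-butyldimethylsilyloxy)-2-(triethylsilyloxy)propyl]-3-methoxy-2,4-bis(methoxymethoxy)benzoic acid | OC(=O)c1c(OCOC)c(OC)c(OCOC)cc1[C@@H](O[Si](C)(C)C(C)(C)C)[C@H](C)O[Si](CC)(CC)CC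
F7 | step 11 | prop-2-en-1-yl 3-methoxy-2,4,5-tris(methoxymethoxy)-6-[(Z)-prop-1-en-1-yl]benzoate | C=CCOC(=O)c1c(OCOC)c(OC)c(OCOC)c(OCOC)c1/C=C\C
F8 | step 11 | prop-2-en-1-yl 3-methoxy-2,4,5-tris(methoxymethoxy)-6-[(2R,3S)-3-methyloxiran-2-yl]benzoate | C=CCOC(=O)c1c(OCOC)c(OC)c(OCOC)c(OCOC)c1[C@H]1O[C@H]1C
F9 | step 11 | prop-2-en-1-yl 3-methoxy-2,4,5-tris(methoxymethoxy)-6-[(4R,5S)-5-methyl-2-oxo-1,3-dioxolan-4-yl]benzoate | C=CCOC(=O)c1c(OCOC)c(OC)c(OCOC)c(OCOC)c1[C@H]1OC(=O)O[C@H]1C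
F10 | step 11 | (3R)-3-[(1S)-1-hydroxyethyl]-6-methoxy-4,5,7-tris(methoxymethoxy)-2-benzofuran-1(3H)-one | O=C1O[C@@H]([C@H](C)O)c2c(OCOC)c(OCOC)c(OC)c(OCOC)c12
F11 | step 11 | (1R)-1-[(1R)-5-methoxy-4,6,7-tris(methoxymethoxy)-3-oxo-1,3-dihydro-2-benzofuran-1-yl]ethyl 6-[(1R,2S)-1-(tert-butyldimethylsilyloxy)-2-(triethylsilyloxy)propyl]-3-methoxy-2,4-bis(methoxymethoxy)benzoate | O=C1O[C@@H]([C@@H](C)OC(=O)c3c(OCOC)c(OC)c(OCOC)cc3[C@@H](O[Si](C)(C)C(C)(C)C)[C@H](C)O[Si](CC)(CC)CC)c2c(OCOC)c(OCOC)c(OC)c(OCOC)c12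
F12 | step 11 | 6-[(1R,2R)-1-(tert-butyldimethylsilyloxy)-2-({6-[(1R,2S)-1-(tert-butyldimethylsilyloxy)-2-hydroxypropyl]-3-methoxy-2,4-bis(methoxymethoxy)benzoyl}oxy)propyl]-3-methoxy-2,4,5-tris(methoxymethoxy)benzoic acid | OC(=O)c1c(OCOC)c(OC)c(OCOC)c(OCOC)c1[C@@H](O[Si](C)(C)C(C)(C)C)[C@@H](C)OC(=O)c1c(OCOC)c(OC)c(OCOC)cc1[C@@H](O[Si](C)(C)C(C)(C)C)[C@H](C)O
F13 | step 11 | penta-MOM macrodiolide with both C1′ oxygens as tert-butyldimethylsilyl ethers | COc1c(OCOC)cc2c(c1OCOC)C(=O)O[C@H](C)[C@H](O[Si](C)(C)C(C)(C)C)c1c(OCOC)c(OCOC)c(OC)c(OCOC)c1C(=O)O[C@H](C)[C@@H]2O[Si](C)(C)C(C)(C)C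
F0 | step 10 | none | none
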